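If a complex takes up its first new ligand by the pseudo-first-order rule of thumb, the percent of starting complex turned into complex with one exchanged at a fixed time follows the incoming ligand charged and ignores the complex charged. I tested that rule on the earlier runs before using it.

| flask | starting complex | incoming ligand | leaving ligand | remark | time |
|---|---|---|---|---|---|
| beta | 6.3 mM | 30 mM | 10 mM | run made earlier |  |
| theta | 30 mM | 30 mM | 10 mM | run made earlier |  |
| eta | 20 mM | 12 mM | 10 mM | run made earlier |  |
| Wednesday's | 20 mM | 30.0 mM | 10.0 mM |  | 12 h |
| Sunday's | 5.0 mM | 8.00 mM | 10.0 mM |  | 12 h |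

| run | time / h | complex with one exchanged / % |
|---|---|---|
| beta | 1.50 | 7.8 |
| beta | 3.00 | 14.4 |
| beta | 5.00 | 19.4 |
| beta | 6.00 | 22.8 |
| beta | 8.00 | 25.8 |
| beta | 10.0 | 28.9 |
| beta | 12.0 | 30.0 |
| theta | 0.667 | 4.4 |
| theta | 2.00 | 9.6 |
| theta | 3.00 | 13.4 |
| theta | 5.00 | 17.4 |
| theta | 8.00 | 21.5 |
| theta | 10.0 | 24.5 |
| theta | 12.0 | 24.6 |
| eta | 2.50 | 5.6 |
| eta | 5.00 | 8.2 |
| eta | 8.00 | 11.3 |
| eta | 10.0 | 12.3 |
| eta | 12.0 | 12.9 |

(standard deviation of a reading: 0.5 percentage points)

- what may be going on: incoming ligand -> decomposed reagent; complex with two exchanged + incoming ligand <-> leaving ligand + complex with three exchanged; complex with one exchanged + incoming ligand <-> leaving ligand + complex with two exchanged; starting complex + incoming ligand <-> leaving ligand + complex with one exchanged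

- the winner by amount of complex with one exchanged, in percent of the starting complex charged; "neither" if no more than 2 percentage points parts them (Wednesday's / Sunday's / neither)
- how much complex with one exchanged is there at the end, in percent of the starting complex charged: Wednesday's
- how much complex with one exchanged is there at the end, in percent of the starting complex charged: Sunday's

The complex half of the rule nearly held. From the beta run to the theta run the starting complex rose by a factor 4.76, at equal ligand, and the last reading fell from 30.0 % to 24.6 %. I wrote this as a weak inverse power of the complex, b = 0.127, which carried the beta reading to 25.9 % for Wednesday's flask.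

The ligand half showed the border. The eta run had the starting complex of Wednesday's flask, but Wednesday's incoming ligand was larger by a ratio of 2.50, while my Wednesday's figure stood to the last eta reading in a ratio of 2.01, less than the rule asks. So I took a = 0.761, the power of the incoming ligand charged by which the percent at 12 h grows at fixed complex, which I call the ligand order. Scaling the eta reading by a and b gave Sunday's flask 11.3 %, so I expected Wednesday's to win by 15 percentage points, more than the margin of 2 points.

The forecast named Wednesday's, with 27 % (25 % to 29 %) for Wednesday's and 9.5 % (8 % to 11 %) for Sunday's, below my figure, and said: “Wednesday's clearly wins.”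

The flasks gave 26.9 % for Wednesday's and 10.8 % for Sunday's, so Wednesday's won.

    incoming ligand → decomposed reagent (k = 8.40 × 10⁻⁴ min⁻¹)
    complex with two exchanged + incoming ligand ⇌ leaving ligand + complex with three exchanged (K = 0.550, k = 0.0180 L mol⁻¹ min⁻¹)
    complex with one exchanged + incoming ligand ⇌ leaving ligand + complex with two exchanged (K = 4.50, k = 0.0160 L mol⁻¹ min⁻¹)
    starting complex + incoming ligand ⇌ leaving ligand + complex with one exchanged (K = 1.00, k = 0.0330 L mol⁻¹ min⁻¹)

In Sunday's flask at 12.0 h, the half-life of the incoming ligand was shorter by decomposition, 14 h, than by the forward first exchange, 79 h. There 49 % of the ligand and 89 % of the starting complex remained. With a = 0.761 and b = 0.127, my reckoning for Sunday's flask stood 0.50 points above the result. For Sunday's flask read at 5.0 h, the same reckoning on the readings of that time gave b = 0.0697, an order of 0.852 in place of 0.761, and 6.39 %. The computed flask holds 6.18 %.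

The data stem from a simulated flask on assumed constants, and the scatter is random.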